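**Plan**

- Oxane numbering used below: O1, C2 (4-hydroxyphenyl), C3 (OH), C4 (ring A, the acylphloroglucinol ring), C5, C6 (arylethyl chain). Target: (2S,3S,4S,6S), i.e. 2,3-cis, 3,4-trans, 4,6-cis, 2,6-trans.
- Retrosynthetic cuts, in order: the two protecting-group sets; the C2–aryl bond together with the C3–O bond (back to a 2,3-enol ether); the ring A–C(=O) bond of the chalcone; then the oxane ring itself at O1–C2 and C4–C5.
- Enabling feature: C2 and C6, the two carbons on O1, are 1,5-related through C3–C4–C5, and C4 carries ring A. The oxane is therefore the δ-lactone of a 5-oxo acid in disguise: C2–C3=C4 as an α,β-unsaturated acyl azolium ion, C5=C6–O1 as the enolate of a methyl ketone.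
- Forward: ring A cinnamoyl fluoride plus silyl enol ether of 4-arylbutan-2-one give the 3,4-dihydropyran-2-one (ring formed); hydrogenation, reduction to the lactol and dehydration give the 2,3-enol ether; ring A is lithiated and acylated to the chalcone; epoxidation and aryl transfer complete the oxane; deprotection.
- Stereochemistry: C4 from the chiral carbene catalyst; C6 by hydrogenation anti to ring A; C3 by epoxidation anti to ring A; C2 by syn (axial) aryl delivery from aluminium.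
- Helpers taken out later: acyl level at C2 and enol level at C6; MOM ethers; a pivalate that keeps the C2 aryl group electron-poor during the acidic deprotection.

Key step: step 7

Assumption: the facial sense of the triazolylidene catalyst is not predicted here; the catalyst enantiomer that delivers (4S)-11 is used, and the sense is to be fixed by correlation on the first batch.

**Route**

Step 1
Reactants: 1 5-methoxybenzene-1,3-diol
Product: 2 1-methoxy-3,5-bis(methoxymethoxy)benzene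
Conditions: MeOCH2Cl, i-Pr2NEt, CH2Cl2, 0 °C → rt
Reagents that add atoms: chloromethyl methyl ether, COCCl
Why: Williamson-type O-alkylation of both phenols should proceed cleanly, and the MOM acetals later direct both ring lithiations.

Step 2
Reactants: 2 1-methoxy-3,5-bis(methoxymethoxy)benzene
Product: 4 4-methoxy-2,6-bis(methoxymethoxy)benzaldehyde, via aryllithium 3 (not isolated)
Conditions: n-BuLi, TMEDA, THF, 0 °C; then DMF, 0 °C → rt; aq NH4Cl
Reagents that add atoms: N,N-dimethylformamide, CN(C)C=O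
Why: Directed ortho-metalation should occur at the carbon flanked by the two chelating MOM ethers, and formylation of the aryllithium gives the aldehyde.

Step 3
Reactants: 4 4-methoxy-2,6-bis(methoxymethoxy)benzaldehyde
Product: 5 (2E)-3-[4-methoxy-2,6-bis(methoxymethoxy)phenyl]prop-2-enoic acid
Conditions: CH2(CO2H)2, pyridine, piperidine (cat.), 90 °C
Reagents that add atoms: malonic acid, OC(=O)CC(=O)O
Why: Knoevenagel–Doebner condensation with decarboxylation should give the E acid, under basic conditions that leave the MOM acetals alone.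

Step 4
Reactants: 5 (2E)-3-[4-methoxy-2,6-bis(methoxymethoxy)phenyl]prop-2-enoic acid
Product: 6 (2E)-3-[4-methoxy-2,6-bis(methoxymethoxy)phenyl]prop-2-enoyl fluoride
Conditions: cyanuric fluoride, pyridine, CH2Cl2, −10 °C → rt
Reagents that add atoms: cyanuric fluoride, Fc1nc(F)nc(F)n1
Why: Deoxyfluorination of a carboxylic acid with cyanuric fluoride is a standard route to stable acyl fluorides and needs no acid.

Step 5
Reactants: 7 4-(4-hydroxyphenyl)butan-2-one
Product: 8 4-[4-(methoxymethoxy)phenyl]butan-2-one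
Conditions: MeOCH2Cl, i-Pr2NEt, CH2Cl2, 0 °C → rt
Reagents that add atoms: chloromethyl methyl ether, COCCl
Why: O-alkylation of the phenol protects it for the enolate, hydride and organolithium steps that follow.

Step 6
Reactants: 8 4-[4-(methoxymethoxy)phenyl]butan-2-one
Product: 10 trimethyl({4-[4-(methoxymethoxy)phenyl]but-1-en-2-yl}oxy)silane, via lithium enolate 9 (not isolated)
Conditions: LiN(i-Pr)2, Me3SiCl (present from the start), THF, −78 °C
Reagents that add atoms: chlorotrimethylsilane, C[Si](C)(C)Cl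
Why: Kinetic deprotonation at the methyl group with internal silyl quench should fix the enolate regiochemistry, so that C5 is the nucleophilic carbon.

Step 7
Reactants: 6 (2E)-3-[4-methoxy-2,6-bis(methoxymethoxy)phenyl]prop-2-enoyl fluoride; 10 trimethyl({4-[4-(methoxymethoxy)phenyl]but-1-en-2-yl}oxy)silane
Product: 11 (4S)-4-[4-methoxy-2,6-bis(methoxymethoxy)phenyl]-6-{2-[4-(methoxymethoxy)phenyl]ethyl}-3,4-dihydro-2H-pyran-2-one
Conditions: 2-tert-butyl-5a,10b-dihydro-4H,6H-indeno[2,1-b][1,2,4]triazolo[4,3-d][1,4]oxazin-2-ium tetrafluoroborate (one enantiomer, 10 mol %), KN(SiMe3)2 (9 mol %), THF, −78 °C → rt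
Reagents that add atoms: none
Why: The free carbene adds to acyl fluoride 6 to give the α,β-unsaturated acyl azolium ion and fluoride, which desilylates 10 to the terminal enolate; the enolate carbon C5 attacks the β-carbon C4 (directly, or by 1,2-addition and [3,3] shift), and after proton transfer the enol oxygen O1 acylates at C2 and releases the catalyst. The closest known reaction type is the carbene-catalysed annulation of α,β-unsaturated acyl fluorides with ketone silyl enol ethers to 3,4-dihydropyran-2-ones, including its enantioselective versions with chiral triazolylidenes. The one ring formed, the dihydropyranone, is closed by lactonisation, a 6-exo-trig attack of O1 on the acyl carbon C2. The only new stereocentre, C4, is set by the chiral triazolylidene, whose indane wall shields one face of the acyl azolium ion. The step needs attack by the methyl-side enolate and C- rather than O-acylation: the first is secured by the regiodefined silyl enol ether, unmasked only by the fluoride set free from 6, and the second is not critical because an O-acylated enol ester re-enters the same catalytic cycle. The two ortho MOM ethers twist ring A out of conjugation, which limits its donor effect at C4 but adds steric hindrance.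

Step 8
Reactants: 11 (4S)-4-[4-methoxy-2,6-bis(methoxymethoxy)phenyl]-6-{2-[4-(methoxymethoxy)phenyl]ethyl}-3,4-dihydro-2H-pyran-2-one
Product: 12 (4R,6S)-4-[4-methoxy-2,6-bis(methoxymethoxy)phenyl]-6-{2-[4-(methoxymethoxy)phenyl]ethyl}oxan-2-one
Conditions: H2 (1 atm), Pd/C, EtOAc, rt
Reagents that add atoms: none
Why: Syn hydrogenation of the enol lactone C5=C6 from the face opposite the bulky C4 aryl group should place the C6 chain cis to ring A (4,6-cis), which sets C6; the C4 descriptor changes by priority only.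

Step 9
Reactants: 12 (4R,6S)-4-[4-methoxy-2,6-bis(methoxymethoxy)phenyl]-6-{2-[4-(methoxymethoxy)phenyl]ethyl}oxan-2-one
Product: 13 (4R,6S)-4-[4-methoxy-2,6-bis(methoxymethoxy)phenyl]-6-{2-[4-(methoxymethoxy)phenyl]ethyl}oxan-2-ol (anomer mixture)
Conditions: i-Bu2AlH (1.1 equiv), CH2Cl2, −78 °C; aq potassium sodium tartrate
Reagents that add atoms: none
Why: Partial reduction of a δ-lactone with one hydride equivalent at −78 °C is the standard lactone-to-lactol reduction and leaves C4 and C6 untouched.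

Step 10
Reactants: 13 (4R,6S)-4-[4-methoxy-2,6-bis(methoxymethoxy)phenyl]-6-{2-[4-(methoxymethoxy)phenyl]ethyl}oxan-2-ol
Product: 15 (2S,4R)-4-[4-methoxy-2,6-bis(methoxymethoxy)phenyl]-2-{2-[4-(methoxymethoxy)phenyl]ethyl}-3,4-dihydro-2H-pyran, via anomeric mesylate 14 (not isolated)
Conditions: MeSO2Cl, Et3N (excess), CH2Cl2, −20 °C → 40 °C
Reagents that add atoms: none
Why: Sulfonylation of the anomeric hydroxyl and base-promoted loss of methanesulfonate through the oxocarbenium ion should give the cyclic enol ether, the usual dehydration of a 2-deoxy lactol.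

Step 11
Reactants: 16 4-(methoxymethoxy)benzaldehyde
Product: 17 (2E)-N-methoxy-3-[4-(methoxymethoxy)phenyl]-N-methylprop-2-enamide
Conditions: (EtO)2P(O)CH2C(O)N(OMe)Me, NaH, THF, 0 °C → rt
Reagents that add atoms: diethyl {2-[methoxy(methyl)amino]-2-oxoethyl}phosphonate, CCOP(=O)(CC(=O)N(C)OC)OCC
Why: Horner–Wadsworth–Emmons olefination with a stabilised phosphonate should give the E unsaturated N-methoxy-N-methylamide.

Step 12
Reactants: 15 (2S,4R)-4-[4-methoxy-2,6-bis(methoxymethoxy)phenyl]-2-{2-[4-(methoxymethoxy)phenyl]ethyl}-3,4-dihydro-2H-pyran; 17 (2E)-N-methoxy-3-[4-(methoxymethoxy)phenyl]-N-methylprop-2-enamide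
Product: 19 (2E)-1-{3-[(2S,4R)-2-{2-[4-(methoxymethoxy)phenyl]ethyl}-3,4-dihydro-2H-pyran-4-yl]-6-methoxy-2,4-bis(methoxymethoxy)phenyl}-3-[4-(methoxymethoxy)phenyl]prop-2-en-1-one, via aryllithium 18 (not isolated)
Conditions: n-BuLi (1.2 equiv), THF, 0 °C; then 17, −78 → 0 °C; aq NH4Cl
Reagents that add atoms: none
Why: Directed ortho-metalation should occur at the ring A carbon between OMOM and OMe (the two free positions are equivalent by rotation about the C4–aryl bond), and acyl substitution on the N-methoxy-N-methylamide stops at the ketone, giving the E chalcone.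

Step 13
Reactants: 20 4-iodophenol
Product: 21 4-iodophenyl 2,2-dimethylpropanoate
Conditions: t-BuCOCl, Et3N, DMAP (cat.), CH2Cl2, 0 °C → rt
Reagents that add atoms: pivaloyl chloride, CC(C)(C)C(Cl)=O
Why: O-acylation gives an ester that survives iodine–magnesium exchange and later makes the C2 aryl group electron-poor.

Step 14
Reactants: 19 (2E)-1-{3-[(2S,4R)-2-{2-[4-(methoxymethoxy)phenyl]ethyl}-3,4-dihydro-2H-pyran-4-yl]-6-methoxy-2,4-bis(methoxymethoxy)phenyl}-3-[4-(methoxymethoxy)phenyl]prop-2-en-1-one; 21 4-iodophenyl 2,2-dimethylpropanoate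
Product: 25 4-[(2S,3S,4S,6S)-3-hydroxy-4-{4-methoxy-2,6-bis(methoxymethoxy)-3-[(2E)-3-[4-(methoxymethoxy)phenyl]prop-2-enoyl]phenyl}-6-{2-[4-(methoxymethoxy)phenyl]ethyl}oxan-2-yl]phenyl 2,2-dimethylpropanoate, via aryl Grignard reagent 22 (not isolated), via triarylaluminium 23 (not isolated), via glycal epoxide 24 (not isolated)
Conditions: 19, dimethyldioxirane (acetone solution), CH2Cl2, −78 → 0 °C, evaporate; separately 21, i-PrMgCl·LiCl, THF, −20 °C, then AlCl3 (one third equiv per aryl), 0 °C; add to the crude epoxide, CH2Cl2, −78 → −30 °C; aq potassium sodium tartrate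
Reagents that add atoms: dimethyldioxirane, CC1(C)OO1
Why: Dimethyldioxirane should epoxidise the electron-rich enol ether from the face anti to the C4 aryl group (the enone reacts far more slowly), and aluminium-assisted opening of this 1,2-anhydro-sugar-type epoxide with internal axial aryl transfer, the syn opening known for organoaluminium reagents, should place the aryl group on C2 cis to the C3 oxygen and trans to the C6 chain.

Step 15
Reactants: 25 4-[(2S,3S,4S,6S)-3-hydroxy-4-{4-methoxy-2,6-bis(methoxymethoxy)-3-[(2E)-3-[4-(methoxymethoxy)phenyl]prop-2-enoyl]phenyl}-6-{2-[4-(methoxymethoxy)phenyl]ethyl}oxan-2-yl]phenyl 2,2-dimethylpropanoate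
Product: 26 4-[(2S,3S,4S,6S)-4-{2,6-dihydroxy-3-[(2E)-3-(4-hydroxyphenyl)prop-2-enoyl]-4-methoxyphenyl}-3-hydroxy-6-[2-(4-hydroxyphenyl)ethyl]oxan-2-yl]phenyl 2,2-dimethylpropanoate
Conditions: HCl (3 M in MeOH), rt
Reagents that add atoms: none
Why: Acid-catalysed acetal exchange should remove the four MOM groups, while the pivalate keeps the C2 aryl group electron-poor and so suppresses ionisation of the C2–O1 benzylic ether, which would epimerise C2 to the equatorial isomer.

Step 16
Reactants: 26 4-[(2S,3S,4S,6S)-4-{2,6-dihydroxy-3-[(2E)-3-(4-hydroxyphenyl)prop-2-enoyl]-4-methoxyphenyl}-3-hydroxy-6-[2-(4-hydroxyphenyl)ethyl]oxan-2-yl]phenyl 2,2-dimethylpropanoate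
Product: 27 (2E)-1-{2,4-dihydroxy-3-[(2S,3S,4S,6S)-3-hydroxy-2-(4-hydroxyphenyl)-6-[2-(4-hydroxyphenyl)ethyl]oxan-4-yl]-6-methoxyphenyl}-3-(4-hydroxyphenyl)prop-2-en-1-one
Conditions: K2CO3 (substoichiometric), MeOH, 0 °C → rt; aq NH4Cl
Reagents that add atoms: none
Why: Base-catalysed methanolysis of the aryl pivalate is non-acidic, so the now electron-rich C2 benzylic ether and the chalcone should both survive.

**Compound list**

1 | 5-methoxybenzene-1,3-diol | COc1cc(O)cc(O)c1 | starting material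
2 | 1-methoxy-3,5-bis(methoxymethoxy)benzene | COCOc1cc(OC)cc(OCOC)c1 | intermediate
3 | [4-methoxy-2,6-bis(methoxymethoxy)phenyl]lithium | COCOc1cc(OC)cc(OCOC)c1[Li] | intermediate
4 | 4-methoxy-2,6-bis(methoxymethoxy)benzaldehyde | COCOc1cc(OC)cc(OCOC)c1C=O | intermediate
5 | (2E)-3-[4-methoxy-2,6-bis(methoxymethoxy)phenyl]prop-2-enoic acid | COCOc1cc(OC)cc(OCOC)c1/C=C/C(=O)O | intermediate
6 | (2E)-3-[4-methoxy-2,6-bis(methoxymethoxy)phenyl]prop-2-enoyl fluoride | COCOc1cc(OC)cc(OCOC)c1/C=C/C(F)=O | intermediate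
7 | 4-(4-hydroxyphenyl)butan-2-one | CC(=O)CCc1ccc(O)cc1 | starting material
8 | 4-[4-(methoxymethoxy)phenyl]butan-2-one | CC(=O)CCc1ccc(OCOC)cc1 | intermediate
9 | lithium 4-[4-(methoxymethoxy)phenyl]but-1-en-2-olate | [Li]OC(=C)CCc1ccc(OCOC)cc1 | intermediate
10 | trimethyl({4-[4-(methoxymethoxy)phenyl]but-1-en-2-yl}oxy)silane | C=C(CCc1ccc(OCOC)cc1)O[Si](C)(C)C | intermediate
11 | (4S)-4-[4-methoxy-2,6-bis(methoxymethoxy)phenyl]-6-{2-[4-(methoxymethoxy)phenyl]ethyl}-3,4-dihydro-2H-pyran-2-one | COCOc1cc(OC)cc(OCOC)c1[C@@H]2C=C(CCc3ccc(OCOC)cc3)OC(=O)C2 | intermediate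
12 | (4R,6S)-4-[4-methoxy-2,6-bis(methoxymethoxy)phenyl]-6-{2-[4-(methoxymethoxy)phenyl]ethyl}oxan-2-one (4,6-cis) | COCOc1cc(OC)cc(OCOC)c1[C@@H]2C[C@H](CCc3ccc(OCOC)cc3)OC(=O)C2 | intermediate
13 | (4R,6S)-4-[4-methoxy-2,6-bis(methoxymethoxy)phenyl]-6-{2-[4-(methoxymethoxy)phenyl]ethyl}oxan-2-ol (anomer mixture) | COCOc1cc(OC)cc(OCOC)c1[C@@H]2C[C@H](CCc3ccc(OCOC)cc3)OC(O)C2 | intermediate
14 | (4R,6S)-4-[4-methoxy-2,6-bis(methoxymethoxy)phenyl]-6-{2-[4-(methoxymethoxy)phenyl]ethyl}oxan-2-yl methanesulfonate | COCOc1cc(OC)cc(OCOC)c1[C@@H]2C[C@H](CCc3ccc(OCOC)cc3)OC(OS(C)(=O)=O)C2 | intermediate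
15 | (2S,4R)-4-[4-methoxy-2,6-bis(methoxymethoxy)phenyl]-2-{2-[4-(methoxymethoxy)phenyl]ethyl}-3,4-dihydro-2H-pyran | COCOc1cc(OC)cc(OCOC)c1[C@@H]2C[C@H](CCc3ccc(OCOC)cc3)OC=C2 | intermediate
16 | 4-(methoxymethoxy)benzaldehyde | COCOc1ccc(C=O)cc1 | starting material
17 | (2E)-N-methoxy-3-[4-(methoxymethoxy)phenyl]-N-methylprop-2-enamide | COCOc1ccc(/C=C/C(=O)N(C)OC)cc1 | intermediate
18 | {3-[(2S,4R)-2-{2-[4-(methoxymethoxy)phenyl]ethyl}-3,4-dihydro-2H-pyran-4-yl]-6-methoxy-2,4-bis(methoxymethoxy)phenyl}lithium | COc1c([Li])c(OCOC)c([C@@H]2C[C@H](CCc3ccc(OCOC)cc3)OC=C2)c(OCOC)c1 | intermediate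
19 | (2E)-1-{3-[(2S,4R)-2-{2-[4-(methoxymethoxy)phenyl]ethyl}-3,4-dihydro-2H-pyran-4-yl]-6-methoxy-2,4-bis(methoxymethoxy)phenyl}-3-[4-(methoxymethoxy)phenyl]prop-2-en-1-one | COc1cc(OCOC)c([C@@H]2C[C@H](CCc3ccc(OCOC)cc3)OC=C2)c(OCOC)c1C(=O)/C=C/c1ccc(OCOC)cc1 | intermediate
20 | 4-iodophenol | Oc1ccc(I)cc1 | starting material
21 | 4-iodophenyl 2,2-dimethylpropanoate | CC(C)(C)C(=O)Oc1ccc(I)cc1 | intermediate
22 | {4-[(2,2-dimethylpropanoyl)oxy]phenyl}magnesium chloride (LiCl complex) | CC(C)(C)C(=O)Oc1ccc([Mg]Cl)cc1 | intermediate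
23 | tris{4-[(2,2-dimethylpropanoyl)oxy]phenyl}aluminium | CC(C)(C)C(=O)Oc1ccc(cc1)[Al](c1ccc(OC(=O)C(C)(C)C)cc1)c1ccc(OC(=O)C(C)(C)C)cc1 | intermediate
24 | 2,3-epoxide of 19 (oxane numbering; epoxide oxygen on the ring face anti to the C4 aryl group) | COc1cc(OCOC)c([C@@H]2C[C@H](CCc3ccc(OCOC)cc3)O[C@H]4O[C@@H]24)c(OCOC)c1C(=O)/C=C/c1ccc(OCOC)cc1 | intermediate
25 | 4-[(2S,3S,4S,6S)-3-hydroxy-4-{4-methoxy-2,6-bis(methoxymethoxy)-3-[(2E)-3-[4-(methoxymethoxy)phenyl]prop-2-enoyl]phenyl}-6-{2-[4-(methoxymethoxy)phenyl]ethyl}oxan-2-yl]phenyl 2,2-dimethylpropanoate | COc1cc(OCOC)c([C@@H]2C[C@H](CCc3ccc(OCOC)cc3)O[C@@H](c3ccc(OC(=O)C(C)(C)C)cc3)[C@H]2O)c(OCOC)c1C(=O)/C=C/c1ccc(OCOC)cc1 | intermediate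
26 | 4-[(2S,3S,4S,6S)-4-{2,6-dihydroxy-3-[(2E)-3-(4-hydroxyphenyl)prop-2-enoyl]-4-methoxyphenyl}-3-hydroxy-6-[2-(4-hydroxyphenyl)ethyl]oxan-2-yl]phenyl 2,2-dimethylpropanoate | COc1cc(O)c([C@@H]2C[C@H](CCc3ccc(O)cc3)O[C@@H](c3ccc(OC(=O)C(C)(C)C)cc3)[C@H]2O)c(O)c1C(=O)/C=C/c1ccc(O)cc1 | intermediate
27 | (2E)-1-{2,4-dihydroxy-3-[(2S,3S,4S,6S)-3-hydroxy-2-(4-hydroxyphenyl)-6-[2-(4-hydroxyphenyl)ethyl]oxan-4-yl]-6-methoxyphenyl}-3-(4-hydroxyphenyl)prop-2-en-1-one | COc1cc(O)c([C@@H]2C[C@H](CCc3ccc(O)cc3)O[C@@H](c3ccc(O)cc3)[C@H]2O)c(O)c1C(=O)/C=C/c1ccc(O)cc1 | target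

**Step count**

Total: 16 steps. Longest linear sequence: 12 steps (1, 2, 3, 4, 7, 8, 9, 10, 12, 14, 15, 16).

**Steps most likely to fail**

Step 7. The conjugate addition may be slow at a β-carbon flanked by a 2,6-disubstituted, electron-rich aryl ring, and facial discrimination may be weak with a simple methyl ketone enolate. The fallback replaces carbene catalysis by iminium catalysis; it sets out from aldehyde 4 and silyl enol ether 10 and comes back at 11. Wittig reaction of 4 with (triphenylphosphoranylidene)acetaldehyde (toluene, 80 °C) should give (2E)-3-[4-methoxy-2,6-bis(methoxymethoxy)phenyl]prop-2-enal F1. Enantioselective Mukaiyama–Michael addition of 10 to F1 under a chiral 5-benzyl-2-tert-butyl-3-methylimidazolidin-4-one salt should give (3S)-3-[4-methoxy-2,6-bis(methoxymethoxy)phenyl]-7-[4-(methoxymethoxy)phenyl]-5-oxoheptanal F2. Chlorite oxidation (NaClO2, NaH2PO4, 2-methylbut-2-ene) should give (3R)-3-[4-methoxy-2,6-bis(methoxymethoxy)phenyl]-7-[4-(methoxymethoxy)phenyl]-5-oxoheptanoic acid F3 (same spatial arrangement; the descriptor changes by priority). Enol-lactonisation of F3 ((COCl)2, then Et3N) closes O1–C2 and returns to 11.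

Step 14. Internal aryl delivery may be lost (external attack, or re-ionisation of the product at C2) and give the equatorial C2 epimer, and the aluminium reagent may attack the enone. The fallback uses external axial attack on an oxocarbenium ion instead of internal delivery; it sets out from 19 and 21 and comes back at 25. Epoxide 24, made as in step 14, is opened with methanol to the methyl glycoside 4-{...}-2-methoxyoxan-3-ol F4 (2-OMe trans to 3-OH, otherwise as 25 without the C2 aryl group). Miyaura borylation of 21 (bis(pinacolato)diboron, PdCl2(dppf), KOAc) gives 4-(4,4,5,5-tetramethyl-1,3,2-dioxaborolan-2-yl)phenyl 2,2-dimethylpropanoate F5, and KHF2 converts it into potassium trifluoro{4-[(2,2-dimethylpropanoyl)oxy]phenyl}borate F6. BF3·OEt2 (MeCN, 0 °C) should then ionise F4 and let F6 transfer its aryl group to the axial face of the oxocarbenium ion, cis to the C3 hydroxyl, giving 25.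

Step 12. Lithiation may occur at other sites (ortho to the OMOM group of the side-chain ring, the vinylic C–H of the enol ether, the C4–H), and the aryllithium may add in conjugate fashion to the amide. The fallback acylates ring A electrophilically after the oxane is complete; it sets out from 15 and comes back at the target 27. Epoxidation of 15 with dimethyldioxirane gives the 2,3-epoxide F7, and aryl transfer from 23 as in step 14 should give 4-[(2S,3S,4S,6S)-3-hydroxy-4-[4-methoxy-2,6-bis(methoxymethoxy)phenyl]-6-{2-[4-(methoxymethoxy)phenyl]ethyl}oxan-2-yl]phenyl 2,2-dimethylpropanoate F8. HCl in MeOH removes the three MOM groups to give 4-[(2S,3S,4S,6S)-4-(2,6-dihydroxy-4-methoxyphenyl)-3-hydroxy-6-[2-(4-hydroxyphenyl)ethyl]oxan-2-yl]phenyl 2,2-dimethylpropanoate F9. Friedel–Crafts acetylation of the free phloroglucinol-type ring A (AcOH, BF3·OEt2) should give 4-[(2S,3S,4S,6S)-4-(3-acetyl-2,6-dihydroxy-4-methoxyphenyl)-3-hydroxy-6-[2-(4-hydroxyphenyl)ethyl]oxan-2-yl]phenyl 2,2-dimethylpropanoate F10, the pivalate keeping the C2 ether acid-stable. Claisen–Schmidt condensation of F10 with 4-hydroxybenzaldehyde (KOH, EtOH–H2O), which also cleaves the pivalate, gives 27.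

**Further compounds**

F1 | step 7 | (2E)-3-[4-methoxy-2,6-bis(methoxymethoxy)phenyl]prop-2-enal | COCOc1cc(OC)cc(OCOC)c1/C=C/C=O
F2 | step 7 | (3S)-3-[4-methoxy-2,6-bis(methoxymethoxy)phenyl]-7-[4-(methoxymethoxy)phenyl]-5-oxoheptanal | COCOc1cc(OC)cc(OCOC)c1[C@@H](CC=O)CC(=O)CCc1ccc(OCOC)cc1
F3 | step 7 | (3R)-3-[4-methoxy-2,6-bis(methoxymethoxy)phenyl]-7-[4-(methoxymethoxy)phenyl]-5-oxoheptanoic acid | COCOc1cc(OC)cc(OCOC)c1[C@@H](CC(=O)O)CC(=O)CCc1ccc(OCOC)cc1
F4 | step 14 | methyl glycoside from 24: 2-methoxyoxan-3-ol with 2-OMe trans to 3-OH and the C4 aryl and C6 chain as in 25 | COc1cc(OCOC)c([C@@H]2C[C@H](CCc3ccc(OCOC)cc3)O[C@H](OC)[C@H]2O)c(OCOC)c1C(=O)/C=C/c1ccc(OCOC)cc1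
F5 | step 14 | 4-(4,4,5,5-tetramethyl-1,3,2-dioxaborolan-2-yl)phenyl 2,2-dimethylpropanoate | CC(C)(C)C(=O)Oc1ccc(cc1)B1OC(C)(C)C(C)(C)O1
F6 | step 14 | potassium trifluoro{4-[(2,2-dimethylpropanoyl)oxy]phenyl}borate | CC(C)(C)C(=O)Oc1ccc(cc1)[B-](F)(F)F.[K+]
F7 | step 12 | 2,3-epoxide of 15 (oxane numbering; epoxide oxygen anti to the C4 aryl group) | COCOc1cc(OC)cc(OCOC)c1[C@@H]2C[C@H](CCc3ccc(OCOC)cc3)O[C@H]4O[C@@H]24
F8 | step 12 | 4-[(2S,3S,4S,6S)-3-hydroxy-4-[4-methoxy-2,6-bis(methoxymethoxy)phenyl]-6-{2-[4-(methoxymethoxy)phenyl]ethyl}oxan-2-yl]phenyl 2,2-dimethylpropanoate | COCOc1cc(OC)cc(OCOC)c1[C@@H]2C[C@H](CCc3ccc(OCOC)cc3)O[C@@H](c3ccc(OC(=O)C(C)(C)C)cc3)[C@H]2O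
F9 | step 12 | 4-[(2S,3S,4S,6S)-4-(2,6-dihydroxy-4-methoxyphenyl)-3-hydroxy-6-[2-(4-hydroxyphenyl)ethyl]oxan-2-yl]phenyl 2,2-dimethylpropanoate | COc1cc(O)c([C@@H]2C[C@H](CCc3ccc(O)cc3)O[C@@H](c3ccc(OC(=O)C(C)(C)C)cc3)[C@H]2O)c(O)c1
F10 | step 12 | 4-[(2S,3S,4S,6S)-4-(3-acetyl-2,6-dihydroxy-4-methoxyphenyl)-3-hydroxy-6-[2-(4-hydroxyphenyl)ethyl]oxan-2-yl]phenyl 2,2-dimethylpropanoate | COc1cc(O)c([C@@H]2C[C@H](CCc3ccc(O)cc3)O[C@@H](c3ccc(OC(=O)C(C)(C)C)cc3)[C@H]2O)c(O)c1C(C)=O
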